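**Remark:** benzofuran numbering (O1, C2, C3, C3a, C4 to C7, C7a) is used for the target and for the corresponding atoms of every precursor; "carbinol carbon" means the exocyclic C(OH)(CH3) carbon on C2; starting materials 1, 3, 7, 12 and 13 are taken to be commercial.

## Retrosynthetic overview

1. The chalcone is cut at C5–C(=O): a C5 aryllithium (ortho-lithiation next to the C4 MOM ether) adds to the cinnamic Weinreb amide 14; global acid deprotection is the last step.
2. Ring B (dihydrofuran: O1, C2, C3, C3a, C7a) is the only ring made; it is cut at C3–C3a and closed by palladium-catalyzed C(sp3)–H arylation of an unfunctionalized methyl group (C3) by an aryl bromide at C3a.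
3. Enabling feature: C3 is a methyl group on C2, held three atoms (C2, O1, C7a) away from C3a, the arene carbon flanked by the oxygen-bearing carbons C4 and C7a; a six-membered palladacycle can form and contract to ring B, and bromine at C3a fixes the site.
4. The acyclic precursor comes from 2-bromoresorcinol and methyl (R)-lactate (Mitsunobu inversion sets C2; the lactate methyl becomes C3); the carbinol carbon is set by chelation-controlled addition of a homoprenyl Grignard reagent to the α-aryloxy methyl ketone.
5. Order of rings: rings A (resorcinol-derived) and C (4-hydroxyphenyl) are bought; ring B is closed in step 7.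

Key step: step 7

## Route

Step 1
Reactants: 1 2-bromobenzene-1,3-diol
Product: 2 2-bromo-3-(methoxymethoxy)phenol
Conditions: MOMCl (1 equiv), K2CO3, acetone, 0 °C to rt; 1 in excess, recovered
Reagents that add atoms: chloromethyl methyl ether (MOMCl), COCCl
Why: Williamson-type O-alkylation of one of two equivalent phenols, kept at the mono-ether stage by limiting MOMCl.

Step 2
Reactants: 2 2-bromo-3-(methoxymethoxy)phenol; 3 methyl (2R)-2-hydroxypropanoate
Product: 4 methyl (2S)-2-[2-bromo-3-(methoxymethoxy)phenoxy]propanoate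
Conditions: PPh3, DIAD, THF, 0 °C to rt
Reagents that add atoms: none
Why: Mitsunobu etherification proceeds by SN2 with inversion at the lactate carbon, which sets C2 as S and brings in C3 as the lactate methyl group.

Step 3
Reactants: 4 methyl (2S)-2-[2-bromo-3-(methoxymethoxy)phenoxy]propanoate
Product: 5 (2S)-2-[2-bromo-3-(methoxymethoxy)phenoxy]-N-methoxy-N-methylpropanamide
Conditions: MeNH(OMe)·HCl, i-PrMgCl, THF, −20 °C
Reagents that add atoms: N,O-dimethylhydroxylamine hydrochloride, CNOC.Cl
Why: Weinreb amide formation by aminolysis of the ester with the magnesium amide at low temperature should leave the α-stereocenter and the electron-rich aryl bromide untouched.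

Step 4
Reactants: 5 (2S)-2-[2-bromo-3-(methoxymethoxy)phenoxy]-N-methoxy-N-methylpropanamide
Product: 6 (3S)-3-[2-bromo-3-(methoxymethoxy)phenoxy]butan-2-one
Conditions: MeMgBr, THF, 0 °C
Reagents that add atoms: methylmagnesium bromide, C[Mg]Br
Why: Weinreb ketone synthesis; the chelated tetrahedral adduct prevents over-addition and keeps the ketone masked from enolization until work-up.

Step 5
Reactants: 6 (3S)-3-[2-bromo-3-(methoxymethoxy)phenoxy]butan-2-one; 7 5-bromo-2-methylpent-2-ene
Product: 9 (2S,3S)-2-[2-bromo-3-(methoxymethoxy)phenoxy]-3,7-dimethyloct-6-en-3-ol, via (4-methylpent-3-en-1-yl)magnesium bromide 8 (not isolated)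
Conditions: 7, Mg, Et2O, rt; then 6, MgBr2·OEt2, CH2Cl2, −78 °C
Reagents that add atoms: none
Why: Chelation-controlled Grignard addition: magnesium bridges the ketone oxygen and the aryl ether oxygen O1 in a five-membered chelate, so the homoprenyl group should add from the face of the C2 hydrogen, opposite the C3 methyl group, which gives the S carbinol carbon next to S-configured C2.

Step 6
Reactants: 9 (2S,3S)-2-[2-bromo-3-(methoxymethoxy)phenoxy]-3,7-dimethyloct-6-en-3-ol
Product: 10 {[(2S,3S)-2-[2-bromo-3-(methoxymethoxy)phenoxy]-3,7-dimethyloct-6-en-3-yl]oxy}triethylsilane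
Conditions: TESOTf, 2,6-lutidine, CH2Cl2, −78 to 0 °C
Reagents that add atoms: triethylsilyl trifluoromethanesulfonate (TESOTf), CC[Si](CC)(CC)OS(=O)(=O)C(F)(F)F
Why: Silylation of the hindered tertiary alcohol with a silyl triflate masks a hydroxyl group that could otherwise bind palladium (C–O coupling, β-carbon elimination) in step 7 and consume base in step 9.

Step 7
Reactants: 10 {[(2S,3S)-2-[2-bromo-3-(methoxymethoxy)phenoxy]-3,7-dimethyloct-6-en-3-yl]oxy}triethylsilane
Product: 11 triethyl{[(2S)-2-[(2S)-4-(methoxymethoxy)-2,3-dihydro-1-benzofuran-2-yl]-6-methylhept-5-en-2-yl]oxy}silane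
Conditions: Pd(OAc)2 (5 mol %), PCy3·HBF4 (10 mol %), PivOH (30 mol %), Cs2CO3, mesitylene, 135 °C
Reagents that add atoms: none
Why: Oxidative addition of the C3a–Br bond to zerovalent palladium (formed in situ from Pd(OAc)2 and PCy3), exchange of bromide for pivalate, concerted metalation–deprotonation of a C–H bond of the C3 methyl group through a six-membered palladacycle (Pd, C3a, C7a, O1, C2, C3) and C(sp2)–C(sp3) reductive elimination form C3–C3a. The closest known reaction type is the palladium-catalyzed intramolecular alkane arylation of 2-bromoaryl alkyl ethers to 2,3-dihydrobenzofurans. Ring B is closed by contraction of the six-membered palladacycle in the reductive elimination, formally a 5-exo alkylation of C3a by C3. No new stereocenter is formed, and C2 and the carbinol carbon are not touched and bear no acidic hydrogen, so both configurations should be carried through unchanged. The step needs site selectivity for the primary C3–H bonds over C2–H, the carbinol methyl group, the chain methylenes and the acetal C–H bonds, and it needs reductive elimination to outrun β-hydride elimination toward C2. This is secured by the preference of the metalation for methyl groups, by the fact that only C3 gives a six-membered palladacycle (C2–H would need a five-membered one, the carbinol methyl a seven-membered one), by the bulky fully substituted carbinol carbon on C2, which turns the methyl group toward the metal, and by the bromine at C3a between C4 and C7a, which leaves no choice of arene position.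

Step 8
Reactants: 12 4-(methoxymethoxy)benzaldehyde; 13 diethyl {2-[methoxy(methyl)amino]-2-oxoethyl}phosphonate
Product: 14 (2E)-N-methoxy-3-[4-(methoxymethoxy)phenyl]-N-methylprop-2-enamide
Conditions: NaH, THF, 0 °C to rt
Reagents that add atoms: none
Why: Horner–Wadsworth–Emmons olefination with a stabilized phosphonate anion should give the E-configured unsaturated Weinreb amide.

Step 9
Reactants: 11 triethyl{[(2S)-2-[(2S)-4-(methoxymethoxy)-2,3-dihydro-1-benzofuran-2-yl]-6-methylhept-5-en-2-yl]oxy}silane; 14 (2E)-N-methoxy-3-[4-(methoxymethoxy)phenyl]-N-methylprop-2-enamide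
Product: 16 (2E)-1-{(2S)-4-(methoxymethoxy)-2-[(2S)-6-methyl-2-(triethylsilyloxy)hept-5-en-2-yl]-2,3-dihydro-1-benzofuran-5-yl}-3-[4-(methoxymethoxy)phenyl]prop-2-en-1-one, via C5 aryllithium 15 (not isolated)
Conditions: s-BuLi, TMEDA, THF, −78 °C; then 14, −78 to 0 °C
Reagents that add atoms: none
Why: Directed ortho-metalation: the MOM ether on C4 is the strongest director and C5 is its only free ortho position; the aryllithium adds 1,2 to the Weinreb amide, whose stable chelate should release the E-enone only on work-up.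

Step 10
Reactants: 16 (2E)-1-{(2S)-4-(methoxymethoxy)-2-[(2S)-6-methyl-2-(triethylsilyloxy)hept-5-en-2-yl]-2,3-dihydro-1-benzofuran-5-yl}-3-[4-(methoxymethoxy)phenyl]prop-2-en-1-one
Product: 17 (2E)-1-[(2S)-4-hydroxy-2-[(2S)-2-hydroxy-6-methylhept-5-en-2-yl]-2,3-dihydro-1-benzofuran-5-yl]-3-(4-hydroxyphenyl)prop-2-en-1-one
Conditions: HCl (3 M aq.), MeOH, rt to 40 °C
Reagents that add atoms: none
Why: Acid-catalyzed acetal exchange removes both MOM ethers and solvolysis removes the triethylsilyl ether in one operation; conditions are kept mild so that the trisubstituted alkene, the tertiary alcohol and the open 2'-hydroxychalcone should survive, and neither stereocenter can epimerize.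

## Compound list

1 | 2-bromobenzene-1,3-diol (2-bromoresorcinol) | Oc1cccc(O)c1Br | starting material
2 | 2-bromo-3-(methoxymethoxy)phenol | COCOc1cccc(O)c1Br | intermediate
3 | methyl (2R)-2-hydroxypropanoate (methyl (R)-lactate) | COC(=O)[C@H](O)C | starting material
4 | methyl (2S)-2-[2-bromo-3-(methoxymethoxy)phenoxy]propanoate | COC(=O)[C@@H](Oc1cccc(OCOC)c1Br)C | intermediate
5 | (2S)-2-[2-bromo-3-(methoxymethoxy)phenoxy]-N-methoxy-N-methylpropanamide | CON(C)C(=O)[C@@H](Oc1cccc(OCOC)c1Br)C | intermediate
6 | (3S)-3-[2-bromo-3-(methoxymethoxy)phenoxy]butan-2-one | CC(=O)[C@@H](Oc1cccc(OCOC)c1Br)C | intermediate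
7 | 5-bromo-2-methylpent-2-ene | CC(C)=CCCBr | starting material
8 | (4-methylpent-3-en-1-yl)magnesium bromide | CC(C)=CCC[Mg]Br | intermediate (not isolated)
9 | (2S,3S)-2-[2-bromo-3-(methoxymethoxy)phenoxy]-3,7-dimethyloct-6-en-3-ol | CC(C)=CCC[C@](C)(O)[C@@H](Oc1cccc(OCOC)c1Br)C | intermediate
10 | {[(2S,3S)-2-[2-bromo-3-(methoxymethoxy)phenoxy]-3,7-dimethyloct-6-en-3-yl]oxy}triethylsilane | CC(C)=CCC[C@](C)(O[Si](CC)(CC)CC)[C@@H](Oc1cccc(OCOC)c1Br)C | intermediate
11 | triethyl{[(2S)-2-[(2S)-4-(methoxymethoxy)-2,3-dihydro-1-benzofuran-2-yl]-6-methylhept-5-en-2-yl]oxy}silane | CC(C)=CCC[C@](C)(O[Si](CC)(CC)CC)[C@@H]1Cc2c(OCOC)cccc2O1 | intermediate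
12 | 4-(methoxymethoxy)benzaldehyde | COCOc1ccc(C=O)cc1 | starting material
13 | diethyl {2-[methoxy(methyl)amino]-2-oxoethyl}phosphonate | CCOP(=O)(CC(=O)N(C)OC)OCC | starting material
14 | (2E)-N-methoxy-3-[4-(methoxymethoxy)phenyl]-N-methylprop-2-enamide | CON(C)C(=O)/C=C/c1ccc(OCOC)cc1 | intermediate
15 | {(2S)-4-(methoxymethoxy)-2-[(2S)-6-methyl-2-(triethylsilyloxy)hept-5-en-2-yl]-2,3-dihydro-1-benzofuran-5-yl}lithium (C5 aryllithium) | CC(C)=CCC[C@](C)(O[Si](CC)(CC)CC)[C@@H]1Cc2c(OCOC)c([Li])ccc2O1 | intermediate (not isolated)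
16 | (2E)-1-{(2S)-4-(methoxymethoxy)-2-[(2S)-6-methyl-2-(triethylsilyloxy)hept-5-en-2-yl]-2,3-dihydro-1-benzofuran-5-yl}-3-[4-(methoxymethoxy)phenyl]prop-2-en-1-one | CC(C)=CCC[C@](C)(O[Si](CC)(CC)CC)[C@@H]1Cc2c(ccc(C(=O)/C=C/c3ccc(OCOC)cc3)c2OCOC)O1 | intermediate
17 | (2E)-1-[(2S)-4-hydroxy-2-[(2S)-2-hydroxy-6-methylhept-5-en-2-yl]-2,3-dihydro-1-benzofuran-5-yl]-3-(4-hydroxyphenyl)prop-2-en-1-one | CC(C)=CCC[C@](C)(O)[C@@H]1Cc2c(ccc(C(=O)/C=C/c3ccc(O)cc3)c2O)O1 | target

## Step count and risks

Total step count: 10. Longest linear sequence: 9 steps (steps 1 to 7, 9 and 10); step 8 is a one-step side branch.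

**Step 7 (key step).** Metalation of a methyl group that sits next to a methine carbon may be slow, so that protodebromination of the arylpalladium species takes over. Alternatively, the palladacycle may lose the C2 hydrogen by β-hydride elimination and give an aryl enol ether instead of ring B.

The fallback sets out from 2 and comes back at 11. It replaces the C–H activation by an aryllithium alkylation on a C3 bromide. Mitsunobu reaction of 2 with methyl (2R)-3-[(tert-butyldiphenylsilyl)oxy]-2-hydroxypropanoate, a known mono-silyl ether of methyl (R)-glycerate, would give methyl (2S)-2-[2-bromo-3-(methoxymethoxy)phenoxy]-3-[(tert-butyldiphenylsilyl)oxy]propanoate F1. The operations of steps 3 to 5 would then give (2S)-2-[2-bromo-3-(methoxymethoxy)phenoxy]-3-[(tert-butyldiphenylsilyl)oxy]-N-methoxy-N-methylpropanamide F2, then (3S)-3-[2-bromo-3-(methoxymethoxy)phenoxy]-4-[(tert-butyldiphenylsilyl)oxy]butan-2-one F3, and, by chelation-controlled addition of 8 (the silyl ether oxygen does not chelate), (2S,3S)-2-[2-bromo-3-(methoxymethoxy)phenoxy]-1-[(tert-butyldiphenylsilyl)oxy]-3,7-dimethyloct-6-en-3-ol F4. TBAF in THF would free the primary alcohol to give (2S,3S)-2-[2-bromo-3-(methoxymethoxy)phenoxy]-3,7-dimethyloct-6-ene-1,3-diol F5. CBr4 and PPh3 would convert only the primary hydroxyl group into (2R,3S)-1-bromo-2-[2-bromo-3-(methoxymethoxy)phenoxy]-3,7-dimethyloct-6-en-3-ol F6. n-BuLi (2.2 equiv, THF, −100 to −78 °C) would deprotonate the tertiary alcohol and exchange the aryl bromine for lithium, and the aryllithium would displace the primary bromide (Parham cyclization, 5-exo-tet) to give (2S)-2-[(2S)-4-(methoxymethoxy)-2,3-dihydro-1-benzofuran-2-yl]-6-methylhept-5-en-2-ol F7. Silylation as in step 6 would give 11.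

**Step 5.** The aryl ether oxygen, flanked by bromine, may chelate magnesium poorly, so that the addition runs with poor facial selectivity or mainly under Felkin–Anh control and gives the epimer at the carbinol carbon. Enolization of the ketone by the Grignard reagent could also erode C2.

The fallback sets out from 5 and comes back at 9. The two carbon groups are introduced in the reverse order, so that non-chelation control leads to the wanted isomer. Grignard reagent 8 would be added to Weinreb amide 5 to give (2S)-2-[2-bromo-3-(methoxymethoxy)phenoxy]-7-methyloct-6-en-3-one F8. MeLi in THF at −78 °C, a poorly chelating combination, would then add under Felkin–Anh control with the aryloxy group anti to the incoming methyl group. This places the methyl group where the chelate model places it as the resident group, and should give 9.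

**Step 9.** Lithiation may lose site selectivity: the ring oxygen O1 can direct metalation to C7, and deprotonation at benzylic C3 would open ring B by elimination of the phenoxide.

The fallback sets out from 11 and comes back at 17. The acyl group is built on the free phenol, where only C5 is ortho to the hydroxyl group. HCl in MeOH would remove the MOM and silyl groups of 11 to give (2S)-2-[(2S)-2-hydroxy-6-methylhept-5-en-2-yl]-2,3-dihydro-1-benzofuran-4-ol F9. Ortho-formylation with MgCl2, Et3N and paraformaldehyde in MeCN at reflux would give (2S)-4-hydroxy-2-[(2S)-2-hydroxy-6-methylhept-5-en-2-yl]-2,3-dihydro-1-benzofuran-5-carbaldehyde F10. Excess MeMgBr would give (2S)-5-(1-hydroxyethyl)-2-[(2S)-2-hydroxy-6-methylhept-5-en-2-yl]-2,3-dihydro-1-benzofuran-4-ol F11 as a mixture of epimers at the new carbinol. MnO2 would oxidize the benzylic alcohol to 1-[(2S)-4-hydroxy-2-[(2S)-2-hydroxy-6-methylhept-5-en-2-yl]-2,3-dihydro-1-benzofuran-5-yl]ethan-1-one F12. Claisen–Schmidt condensation of F12 with 4-hydroxybenzaldehyde (KOH, EtOH) would give 17.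

## Further compounds

F1 | step 7 | methyl (2S)-2-[2-bromo-3-(methoxymethoxy)phenoxy]-3-[(tert-butyldiphenylsilyl)oxy]propanoate | COC(=O)[C@@H](Oc1cccc(OCOC)c1Br)CO[Si](c1ccccc1)(c1ccccc1)C(C)(C)C
F2 | step 7 | (2S)-2-[2-bromo-3-(methoxymethoxy)phenoxy]-3-[(tert-butyldiphenylsilyl)oxy]-N-methoxy-N-methylpropanamide | CON(C)C(=O)[C@@H](Oc1cccc(OCOC)c1Br)CO[Si](c1ccccc1)(c1ccccc1)C(C)(C)C
F3 | step 7 | (3S)-3-[2-bromo-3-(methoxymethoxy)phenoxy]-4-[(tert-butyldiphenylsilyl)oxy]butan-2-one | CC(=O)[C@@H](Oc1cccc(OCOC)c1Br)CO[Si](c1ccccc1)(c1ccccc1)C(C)(C)C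
F4 | step 7 | (2S,3S)-2-[2-bromo-3-(methoxymethoxy)phenoxy]-1-[(tert-butyldiphenylsilyl)oxy]-3,7-dimethyloct-6-en-3-ol | CC(C)=CCC[C@](C)(O)[C@@H](Oc1cccc(OCOC)c1Br)CO[Si](c1ccccc1)(c1ccccc1)C(C)(C)C
F5 | step 7 | (2S,3S)-2-[2-bromo-3-(methoxymethoxy)phenoxy]-3,7-dimethyloct-6-ene-1,3-diol | CC(C)=CCC[C@](C)(O)[C@@H](Oc1cccc(OCOC)c1Br)CO
F6 | step 7 | (2R,3S)-1-bromo-2-[2-bromo-3-(methoxymethoxy)phenoxy]-3,7-dimethyloct-6-en-3-ol | CC(C)=CCC[C@](C)(O)[C@@H](Oc1cccc(OCOC)c1Br)CBr
F7 | step 7 | (2S)-2-[(2S)-4-(methoxymethoxy)-2,3-dihydro-1-benzofuran-2-yl]-6-methylhept-5-en-2-ol | CC(C)=CCC[C@](C)(O)[C@@H]1Cc2c(OCOC)cccc2O1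
F8 | step 5 | (2S)-2-[2-bromo-3-(methoxymethoxy)phenoxy]-7-methyloct-6-en-3-one | CC(C)=CCCC(=O)[C@@H](Oc1cccc(OCOC)c1Br)C
F9 | step 9 | (2S)-2-[(2S)-2-hydroxy-6-methylhept-5-en-2-yl]-2,3-dihydro-1-benzofuran-4-ol | CC(C)=CCC[C@](C)(O)[C@@H]1Cc2c(O)cccc2O1
F10 | step 9 | (2S)-4-hydroxy-2-[(2S)-2-hydroxy-6-methylhept-5-en-2-yl]-2,3-dihydro-1-benzofuran-5-carbaldehyde | CC(C)=CCC[C@](C)(O)[C@@H]1Cc2c(O)c(C=O)ccc2O1
F11 | step 9 | (2S)-5-(1-hydroxyethyl)-2-[(2S)-2-hydroxy-6-methylhept-5-en-2-yl]-2,3-dihydro-1-benzofuran-4-ol | CC(C)=CCC[C@](C)(O)[C@@H]1Cc2c(O)c(C(C)O)ccc2O1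
F12 | step 9 | 1-[(2S)-4-hydroxy-2-[(2S)-2-hydroxy-6-methylhept-5-en-2-yl]-2,3-dihydro-1-benzofuran-5-yl]ethan-1-one | CC(C)=CCC[C@](C)(O)[C@@H]1Cc2c(O)c(C(C)=O)ccc2O1
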